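**Plan** (prostanoid numbering: C1 = ester carbon, ring = C8–C12)

1. Cuts: the C7 acetate and its silyl precursor; then the ring bond C8–C12, which unravels the chlorocyclopentenone to a 3-chloro-5-alkyl-2-furylcarbinol; then furan C9–C8 (furylmetal + aldehyde), furan C12–C13 (allylation) and C6–C7 (alkynylation).
2. Enabling feature: ring carbons C8–C12 carry oxygen on C9 (ketone) and on C12 (tertiary carbinol) in a 1,4-relation across the C10=C11 double bond, with H on C8 and Cl on C10. This is a furan (its oxygen bridging C9 and C12, Cl on its C3) in hydrated, ring-contracted form, so a dearomatising 4π closure can make it; the closure parallels the oxidopentadienyl cation closure of coral prostanoid biogenesis.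
3. Forward: aldehyde fragment (steps 1–3), chlorofuran fragment (steps 4–7), union (step 8), semihydrogenation (step 9), ring closure as the last skeletal bond and only ring (step 10), desilylation and acetylation (steps 11–12).
4. Stereochemistry: C7 from catalytic asymmetric alkynylation; C12 from C7-controlled torquoselective conrotation; C8 by equilibration alpha to the ketone; 5Z from Lindlar reduction; 14Z from (Z)-oct-2-en-1-ol.

Key step: step 10

Remark (assumption): the rearrangement is taken to follow the usual course of 5-alkyl-2-furylcarbinols, with the entering hydroxyl rotating outward, so the first-formed ketone has the C12 hydroxyl trans to the C8 substituent and is then equilibrated at C8.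

**Route**

Step 1
Reactants: 1 methyl hex-5-ynoate; 2 (2E)-but-2-enal
Product: 3 methyl (7R,8E)-7-hydroxydec-8-en-5-ynoate
Conditions: Me2Zn (3 equiv), (S,S)-ProPhenol (10 mol%), Ph3P=O (20 mol%), toluene, 0 °C, 1 in excess; then 2
Reagents that add atoms: none
Why: Zinc alkynylide 1,2-addition to the enal inside the dinuclear zinc–ProPhenol pocket (Trost asymmetric alkynylation) tolerates the ester and sets the C7 carbinol centre by face-selective delivery; the sense should be checked by Mosher analysis and the ligand antipode exchanged if it is opposite.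

Step 2
Reactants: 3 methyl (7R,8E)-7-hydroxydec-8-en-5-ynoate
Product: 4 methyl (7R,8E)-7-[(tert-butyldiphenylsilyl)oxy]dec-8-en-5-ynoate
Conditions: TBDPSCl, imidazole, DMF, rt
Reagents that add atoms: tert-butyl(chloro)diphenylsilane, CC(C)(C)[Si](Cl)(c1ccccc1)c1ccccc1
Why: Standard silyl ether formation on a secondary propargylic alcohol gives the acid-stable, non-chelating ether needed through step 10.

Step 3
Reactants: 4 methyl (7R,8E)-7-[(tert-butyldiphenylsilyl)oxy]dec-8-en-5-ynoate
Product: 5 methyl (7S)-7-[(tert-butyldiphenylsilyl)oxy]-8-oxooct-5-ynoate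
Conditions: O3, CH2Cl2, −78 °C (Sudan red end point); Me2S, −78 °C → rt; used crude at once
Reagents that add atoms: ozone, [O-][O+]=O
Why: Ozonolysis cleaves the disubstituted alkene far faster than the internal alkyne and reductive work-up gives the α-silyloxy aldehyde without touching C7 (the descriptor changes from R to S only through CIP priorities).

Step 4
Reactants: 6 3-bromofuran
Product: 8 (3-bromofuran-2-yl)trimethylsilane, via 3-bromo-2-furyllithium 7 (not isolated)
Conditions: LiN(iPr)2 (LDA), THF, −78 °C; Me3SiCl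
Reagents that add atoms: chlorotrimethylsilane, C[Si](C)(C)Cl
Why: Directed deprotonation at the α-carbon flanked by bromine followed by silyl quench blocks this position for step 7.

Step 5
Reactants: 8 (3-bromofuran-2-yl)trimethylsilane
Product: 10 (3-chlorofuran-2-yl)trimethylsilane, via 3-furyllithium 9 (not isolated)
Conditions: n-BuLi, Et2O, −78 °C; C2Cl6, −78 °C → rt
Reagents that add atoms: hexachloroethane, ClC(Cl)(Cl)C(Cl)(Cl)Cl
Why: Bromine–lithium exchange at low temperature and electrophilic chlorination of the 3-furyllithium swap bromine for chlorine before the lithium can migrate to the free α-position.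

Step 6
Reactants: 11 (2Z)-oct-2-en-1-ol
Product: 12 (2Z)-1-bromooct-2-ene
Conditions: CBr4, PPh3, CH2Cl2, 0 °C
Reagents that add atoms: tetrabromomethane, BrC(Br)(Br)Br
Why: Appel bromination of a primary allylic alcohol proceeds by SN2 at carbon without allylic transposition and with retention of the Z geometry.

Step 7
Reactants: 10 (3-chlorofuran-2-yl)trimethylsilane; 12 (2Z)-1-bromooct-2-ene
Product: 15 4-chloro-2-[(2Z)-oct-2-en-1-yl]furan, via 5-furyllithium 13 (not isolated), via silylfuran 14 (not isolated)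
Conditions: n-BuLi, THF, −78 → −20 °C; 12, −78 °C → rt; then Bu4NF, THF, 0 °C → rt
Reagents that add atoms: none
Why: α-Lithiation at the only free α-position, SN2 alkylation of the furyllithium by the primary allylic bromide (as in furan terpenoid and jasmone syntheses) and fluoride protodesilylation, eased by the adjacent chlorine, give the 2,4-disubstituted furan.

Step 8
Reactants: 15 4-chloro-2-[(2Z)-oct-2-en-1-yl]furan; 5 methyl (7S)-7-[(tert-butyldiphenylsilyl)oxy]-8-oxooct-5-ynoate
Product: 18 methyl (7S)-7-[(tert-butyldiphenylsilyl)oxy]-8-{3-chloro-5-[(2Z)-oct-2-en-1-yl]furan-2-yl}-8-hydroxyoct-5-ynoate (C8 epimers), via furyllithium 16 (not isolated), via furylcerium dichloride 17 (not isolated)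
Conditions: LiN(iPr)2 (LDA), THF, −78 °C; anhydrous CeCl3, −78 °C; 5, −78 °C
Reagents that add atoms: none
Why: Deprotonation at the α-carbon next to chlorine, transmetalation to the weakly basic organocerium and 1,2-addition to the aldehyde spare the ester and avoid enolising the aldehyde; the new C8 centre needs no control because it is ionised in step 10.

Step 9
Reactants: 18 methyl (7S)-7-[(tert-butyldiphenylsilyl)oxy]-8-{3-chloro-5-[(2Z)-oct-2-en-1-yl]furan-2-yl}-8-hydroxyoct-5-ynoate (C8 epimers)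
Product: 19 methyl (5Z,7S)-7-[(tert-butyldiphenylsilyl)oxy]-8-{3-chloro-5-[(2Z)-oct-2-en-1-yl]furan-2-yl}-8-hydroxyoct-5-enoate (C8 epimers)
Conditions: H2 (1 atm), Pd/CaCO3 poisoned with Pb(OAc)2 (Lindlar catalyst), quinoline, EtOAc, rt
Reagents that add atoms: none
Why: Lindlar semihydrogenation adds H2 syn to the alkyne to give the 5Z alkene, while the poisoned catalyst leaves the existing Z alkene, the furan and the C–Cl bond alone.

Step 10
Reactants: 19 methyl (5Z,7S)-7-[(tert-butyldiphenylsilyl)oxy]-8-{3-chloro-5-[(2Z)-oct-2-en-1-yl]furan-2-yl}-8-hydroxyoct-5-enoate (C8 epimers)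
Product: 21 methyl (5Z,7S)-7-[(tert-butyldiphenylsilyl)oxy]-7-{(1R,5S)-3-chloro-5-hydroxy-5-[(2Z)-oct-2-en-1-yl]-2-oxocyclopent-3-en-1-yl}hept-5-enoate, via 8-epimer 20 (not isolated)
Conditions: Dy(OTf)3 (10 mol%), t-BuOH/H2O 5:1, 80 °C; crude 20 then DBU (0.1 equiv), CH2Cl2, 0 °C
Reagents that add atoms: water, O
Why: Dy(OTf)3 ionises the furylic C8 hydroxyl to a furan-stabilised cation, water adds at the alkyl-bearing furan carbon (C12) and the hemiketal opens to a 2,5-dihydroxypentadienyl cation spanning C8–C12 (oxygen on C9 and C12, chlorine on C10), which closes the C8–C12 bond by thermally allowed conrotatory 4π electrocyclisation and loses a proton to give the 2-chloro-4-hydroxycyclopent-2-enone. The closest known reaction is the Piancatelli rearrangement of 5-alkyl-2-furylcarbinols to 4-hydroxy-4-alkylcyclopentenones, a counterpart of the oxidopentadienyl cation closure in coral prostanoid biogenesis; the only ring of the target closes by this 4π conrotation (a five-atom electrocyclisation, not a polar 5-endo attack). The C7 branch on C8 and the entering hydroxyl on C12 both sit outward, so conrotation places the C12 hydroxyl trans to the C8 substituent in 20. The sense of conrotation is set by the C7 stereocentre: with C7–H in the dienol plane facing the C9 oxygen (allylic 1,3-strain), the alkenyl carbon C6 lies anti and the electron-poor C–OSi bond gauche to the bond forming at the enol-like terminus C8, which should lead to 8S,12S. C12 is then fixed, whereas C8, alpha to the ketone, is equilibrated by catalytic DBU to the more stable 8R epimer 21, in which the bulky C7 branch is trans to the octenyl chain and cis to the small hydroxyl. The step needs torquoselectivity, which rests on the single C7 stereocentre and its non-chelating silyl ether, and chemoselectivity, which rests on the mild water-tolerant Lewis acid (silyl ether, ester and both Z alkenes untouched) and on brief catalytic base (no loss of the C12 hydroxyl or the C7 silyloxy group from the C8 enolate).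

Step 11
Reactants: 21 methyl (5Z,7S)-7-[(tert-butyldiphenylsilyl)oxy]-7-{(1R,5S)-3-chloro-5-hydroxy-5-[(2Z)-oct-2-en-1-yl]-2-oxocyclopent-3-en-1-yl}hept-5-enoate
Product: 22 methyl (5Z,7S)-7-{(1R,5S)-3-chloro-5-hydroxy-5-[(2Z)-oct-2-en-1-yl]-2-oxocyclopent-3-en-1-yl}-7-hydroxyhept-5-enoate
Conditions: HF·pyridine, THF/pyridine, 0 °C → rt
Reagents that add atoms: none
Why: Fluoride cleavage of the silyl ether under buffered weakly acidic conditions is chosen over basic fluoride to avoid retro-aldol opening and β-elimination of the β-oxy ketone.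

Step 12
Reactants: 22 methyl (5Z,7S)-7-{(1R,5S)-3-chloro-5-hydroxy-5-[(2Z)-oct-2-en-1-yl]-2-oxocyclopent-3-en-1-yl}-7-hydroxyhept-5-enoate
Product: 23 punaglandin 8, methyl (5Z,7S)-7-acetoxy-7-{(1R,5S)-3-chloro-5-hydroxy-5-[(2Z)-oct-2-en-1-yl]-2-oxocyclopent-3-en-1-yl}hept-5-enoate
Conditions: Ac2O, pyridine, DMAP (5 mol%), CH2Cl2, 0 °C
Reagents that add atoms: acetic anhydride, CC(=O)OC(C)=O
Why: Acylation takes the secondary allylic C7 hydroxyl while the hindered tertiary C12 hydroxyl stays free, and low temperature and short time limit elimination of the β-acetoxy ketone.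

**Compound list**

1 | methyl hex-5-ynoate | COC(=O)CCCC#C | starting material
2 | (2E)-but-2-enal | C/C=C/C=O | starting material
3 | methyl (7R,8E)-7-hydroxydec-8-en-5-ynoate | COC(=O)CCCC#C[C@H](O)/C=C/C | intermediate
4 | methyl (7R,8E)-7-[(tert-butyldiphenylsilyl)oxy]dec-8-en-5-ynoate | COC(=O)CCCC#C[C@H](O[Si](c1ccccc1)(c1ccccc1)C(C)(C)C)/C=C/C | intermediate
5 | methyl (7S)-7-[(tert-butyldiphenylsilyl)oxy]-8-oxooct-5-ynoate | COC(=O)CCCC#C[C@H](O[Si](c1ccccc1)(c1ccccc1)C(C)(C)C)C=O | intermediate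
6 | 3-bromofuran | Brc1ccoc1 | starting material
7 | (3-bromofuran-2-yl)lithium | [Li]c1occc1Br | intermediate
8 | (3-bromofuran-2-yl)trimethylsilane | C[Si](C)(C)c1occc1Br | intermediate
9 | [2-(trimethylsilyl)furan-3-yl]lithium | [Li]c1ccoc1[Si](C)(C)C | intermediate
10 | (3-chlorofuran-2-yl)trimethylsilane | C[Si](C)(C)c1occc1Cl | intermediate
11 | (2Z)-oct-2-en-1-ol | CCCCC/C=C\CO | starting material
12 | (2Z)-1-bromooct-2-ene | CCCCC/C=C\CBr | intermediate
13 | [4-chloro-5-(trimethylsilyl)furan-2-yl]lithium | [Li]c1cc(Cl)c(o1)[Si](C)(C)C | intermediate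
14 | {3-chloro-5-[(2Z)-oct-2-en-1-yl]furan-2-yl}trimethylsilane | CCCCC/C=C\Cc1cc(Cl)c(o1)[Si](C)(C)C | intermediate
15 | 4-chloro-2-[(2Z)-oct-2-en-1-yl]furan | CCCCC/C=C\Cc1cc(Cl)co1 | intermediate
16 | {3-chloro-5-[(2Z)-oct-2-en-1-yl]furan-2-yl}lithium | CCCCC/C=C\Cc1cc(Cl)c([Li])o1 | intermediate
17 | {3-chloro-5-[(2Z)-oct-2-en-1-yl]furan-2-yl}cerium dichloride | CCCCC/C=C\Cc1cc(Cl)c(o1)[Ce](Cl)Cl | intermediate
18 | methyl (7S)-7-[(tert-butyldiphenylsilyl)oxy]-8-{3-chloro-5-[(2Z)-oct-2-en-1-yl]furan-2-yl}-8-hydroxyoct-5-ynoate (C8 epimers) | CCCCC/C=C\Cc1cc(Cl)c(o1)C(O)[C@@H](O[Si](c1ccccc1)(c1ccccc1)C(C)(C)C)C#CCCCC(=O)OC | intermediate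
19 | methyl (5Z,7S)-7-[(tert-butyldiphenylsilyl)oxy]-8-{3-chloro-5-[(2Z)-oct-2-en-1-yl]furan-2-yl}-8-hydroxyoct-5-enoate (C8 epimers) | CCCCC/C=C\Cc1cc(Cl)c(o1)C(O)[C@@H](O[Si](c1ccccc1)(c1ccccc1)C(C)(C)C)/C=C\CCCC(=O)OC | intermediate
20 | methyl (5Z,7S)-7-[(tert-butyldiphenylsilyl)oxy]-7-{(1S,5S)-3-chloro-5-hydroxy-5-[(2Z)-oct-2-en-1-yl]-2-oxocyclopent-3-en-1-yl}hept-5-enoate | CCCCC/C=C\C[C@@]1(O)C=C(Cl)C(=O)[C@H]1[C@H](/C=C\CCCC(=O)OC)O[Si](c1ccccc1)(c1ccccc1)C(C)(C)C | intermediate
21 | methyl (5Z,7S)-7-[(tert-butyldiphenylsilyl)oxy]-7-{(1R,5S)-3-chloro-5-hydroxy-5-[(2Z)-oct-2-en-1-yl]-2-oxocyclopent-3-en-1-yl}hept-5-enoate | CCCCC/C=C\C[C@@]1(O)C=C(Cl)C(=O)[C@@H]1[C@H](/C=C\CCCC(=O)OC)O[Si](c1ccccc1)(c1ccccc1)C(C)(C)C | intermediate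
22 | methyl (5Z,7S)-7-{(1R,5S)-3-chloro-5-hydroxy-5-[(2Z)-oct-2-en-1-yl]-2-oxocyclopent-3-en-1-yl}-7-hydroxyhept-5-enoate | CCCCC/C=C\C[C@@]1(O)C=C(Cl)C(=O)[C@@H]1[C@H](/C=C\CCCC(=O)OC)O | intermediate
23 | punaglandin 8 | CCCCC/C=C\C[C@@]1(O)C=C(Cl)C(=O)[C@@H]1[C@H](/C=C\CCCC(=O)OC)OC(C)=O | target

**Totals and risks**

Total steps: 12. Longest linear sequence: 8 steps (steps 4, 5, 7, 8, 9, 10, 11, 12; the branch through steps 1–3 is equally long).

Step 10. The conrotation may run with poor or opposite torquoselectivity (bond formation anti to the bulky silyloxy group), so that C12 is formed with the wrong configuration relative to C7. Fallback: the C7 centre is used in mirror-image form and inverted at the end. Setting out from 1 and 2, step 1 with the other ligand antipode gives methyl (7S,8E)-7-hydroxydec-8-en-5-ynoate F1. Steps 2 and 3 give methyl (7S,8E)-7-[(tert-butyldiphenylsilyl)oxy]dec-8-en-5-ynoate F2 and methyl (7R)-7-[(tert-butyldiphenylsilyl)oxy]-8-oxooct-5-ynoate F3. Steps 8 and 9 with 15 give the 7R furylcarbinol alkyne F4 and the 7R furylcarbinol Z-alkene F5. The rearrangement, now anti to the silyloxy group, gives the (7R,8S,12S) ketone F6 and, after equilibration, the (7R,8R,12S) ketone F7. HF·pyridine gives the 7-epi alcohol F8. A Mitsunobu reaction (AcOH, PPh3, diisopropyl azodicarboxylate, toluene, 0 °C) inverts C7 while installing the acetate and comes back to the route at 23.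

Step 8. The furylmetal may act as a base toward the aldehyde (enolisation with loss of the C7 configuration) or attack the ester. Fallback: a Nozaki–Hiyama–Kishi union under non-basic conditions. Setting out from 15, lithiation as in step 8 and an iodine quench give 3-chloro-2-iodo-5-[(2Z)-oct-2-en-1-yl]furan F9; CrCl2 (4 equiv) and NiCl2 (2 mol%) in DMF at rt couple F9 with 5 and come back to the route at 18.

Step 7. The furyllithium may attack the γ-carbon of the allylic bromide (SN2′ branching) or the Z geometry may erode. Fallback: the chain is built by olefination. Setting out from 13 (made as in step 7), ethylene oxide and BF3·OEt2 (THF, −78 °C) give 2-[4-chloro-5-(trimethylsilyl)furan-2-yl]ethan-1-ol F10. Dess–Martin periodinane gives 2-[4-chloro-5-(trimethylsilyl)furan-2-yl]acetaldehyde F11. A salt-free Z-selective Wittig reaction with the ylide from hexyltriphenylphosphonium bromide and NaN(SiMe3)2 (THF, −78 °C) comes back to the route at 14, which is desilylated as in step 7.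

**Further compounds**

F1 | step 10 | methyl (7S,8E)-7-hydroxydec-8-en-5-ynoate | COC(=O)CCCC#C[C@@H](O)/C=C/C
F2 | step 10 | methyl (7S,8E)-7-[(tert-butyldiphenylsilyl)oxy]dec-8-en-5-ynoate | COC(=O)CCCC#C[C@@H](O[Si](c1ccccc1)(c1ccccc1)C(C)(C)C)/C=C/C
F3 | step 10 | methyl (7R)-7-[(tert-butyldiphenylsilyl)oxy]-8-oxooct-5-ynoate | COC(=O)CCCC#C[C@@H](O[Si](c1ccccc1)(c1ccccc1)C(C)(C)C)C=O
F4 | step 10 | methyl (7R)-7-[(tert-butyldiphenylsilyl)oxy]-8-{3-chloro-5-[(2Z)-oct-2-en-1-yl]furan-2-yl}-8-hydroxyoct-5-ynoate (C8 epimers) | CCCCC/C=C\Cc1cc(Cl)c(o1)C(O)[C@H](O[Si](c1ccccc1)(c1ccccc1)C(C)(C)C)C#CCCCC(=O)OC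
F5 | step 10 | methyl (5Z,7R)-7-[(tert-butyldiphenylsilyl)oxy]-8-{3-chloro-5-[(2Z)-oct-2-en-1-yl]furan-2-yl}-8-hydroxyoct-5-enoate (C8 epimers) | CCCCC/C=C\Cc1cc(Cl)c(o1)C(O)[C@H](O[Si](c1ccccc1)(c1ccccc1)C(C)(C)C)/C=C\CCCC(=O)OC
F6 | step 10 | methyl (5Z,7R)-7-[(tert-butyldiphenylsilyl)oxy]-7-{(1S,5S)-3-chloro-5-hydroxy-5-[(2Z)-oct-2-en-1-yl]-2-oxocyclopent-3-en-1-yl}hept-5-enoate | CCCCC/C=C\C[C@@]1(O)C=C(Cl)C(=O)[C@H]1[C@@H](/C=C\CCCC(=O)OC)O[Si](c1ccccc1)(c1ccccc1)C(C)(C)C
F7 | step 10 | methyl (5Z,7R)-7-[(tert-butyldiphenylsilyl)oxy]-7-{(1R,5S)-3-chloro-5-hydroxy-5-[(2Z)-oct-2-en-1-yl]-2-oxocyclopent-3-en-1-yl}hept-5-enoate | CCCCC/C=C\C[C@@]1(O)C=C(Cl)C(=O)[C@@H]1[C@@H](/C=C\CCCC(=O)OC)O[Si](c1ccccc1)(c1ccccc1)C(C)(C)C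
F8 | step 10 | methyl (5Z,7R)-7-{(1R,5S)-3-chloro-5-hydroxy-5-[(2Z)-oct-2-en-1-yl]-2-oxocyclopent-3-en-1-yl}-7-hydroxyhept-5-enoate | CCCCC/C=C\C[C@@]1(O)C=C(Cl)C(=O)[C@@H]1[C@@H](/C=C\CCCC(=O)OC)O
F9 | step 8 | 3-chloro-2-iodo-5-[(2Z)-oct-2-en-1-yl]furan | CCCCC/C=C\Cc1cc(Cl)c(I)o1
F10 | step 7 | 2-[4-chloro-5-(trimethylsilyl)furan-2-yl]ethan-1-ol | OCCc1cc(Cl)c(o1)[Si](C)(C)C
F11 | step 7 | 2-[4-chloro-5-(trimethylsilyl)furan-2-yl]acetaldehyde | O=CCc1cc(Cl)c(o1)[Si](C)(C)C
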